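## Structural features

The target is a 1,7-dioxaspiro[4.4]nonane-2,6-dione: two γ-lactones that share the quaternary carbon C3. Ring A (C3, C4, C5, O, C3') carries only the dec-9-enyl chain, at C5 (R). Ring B (C3, O, C0, C1, C2) carries three contiguous oxygenated stereocentres: the secondary carbinol C1 (R), the fully substituted C2 (R) with a hydroxyl and a free carboxylic acid, and the spiro carbon C3 (S). The C1 and C2 hydroxyls are trans on ring B; the C2 hydroxyl lies on the ring B face occupied by the ring A carbonyl C3', while the C2 carboxyl and the C1 hydroxyl lie on the face of C4. Across ring A, the ring B oxygen on C3 is trans to the chain. Fragile elements are the two lactones (acyl attack by bases, translactonisation), the isolated terminal alkene (excludes osmium-based, peracid-excess and hydrogenolytic chemistry), and the two fully substituted carbons C2 and C3, which cannot be epimerised, so any error there is permanent. The real difficulty is the dense C1–C2–C3 triad, which sits far from C5, a centre that can give only weak 1,3-control. The key step exploits the fact that a trans C1/C2 diol with a carboxyl on C2 is the anti-dioxygenation pattern of a ring B butenolide whose C1=C2 bond is activated from both ends (C0 lactone carbonyl, C2 ester): a nucleophilic peroxide epoxidises only that alkene, and the epoxide can be opened only at C1.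

## Logic of the disconnections

13 ⇒ 11 (through 12). The C1–OH bond is cut back to a C1–C2 epoxide and the C2 carboxyl is masked as its tert-butyl ester. Anti opening of a cis-fused epoxide gives the trans diol by mechanism, and C2 is quaternary, so only C1 can be attacked. The gain is that C1 and C2 stop being separate stereochemical problems: both follow from the face that the epoxide occupies in 11. The demand is that hydration of the acid 12 must outrun its decarboxylation and leave both lactones and the alkene intact.

11 ⇒ 10. Both oxirane bonds, C1–O and C2–O, are cut. The C1=C2 bond of 10 is electron-poor, so a nucleophilic peroxide should react there and nowhere else, and the chain alkene needs no mask. Two stereocentres and one ring disappear; 10 keeps only C3 and C5. The demand is oxygen delivery on the face syn to C3' and anti to C4, with no acyl attack on the lactones. The tert-butyl ester and free alkene are kept in 10 because the ester resists peroxide and leaves in the acid step that also opens the epoxide.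

10 ⇒ 7 + 8. The C1=C2 double bond and the ring B acyl–oxygen bond (C0–O on C3) are cut. This is the tertiary α-ketol plus two-carbon ketenylidene retron, and it removes ring B altogether. The demand is that the hindered tertiary hydroxyl of 7 adds to 8 and that the ylide 9 then selects the α-keto ester carbonyl over the lactone and ester carbonyls.

7 ⇒ 6. The C3–O bond is cut. C3 of 6 is the central carbon of a 1,3-dicarbonyl system, so it enolises under mild base and accepts electrophilic oxygen. The quaternary stereocentre is removed, and 6 has C5 as its only fixed centre. The demand is oxygen transfer anti to the C5 chain by an oxidant that ignores the alkene.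

6 ⇒ 4 + 5. The C3–C2 bond is cut (Claisen retron). 5 cannot enolise and delivers C2 together with the C2 carboxyl, already as the tert-butyl ester that lasts to the final step. The demand is two equivalents of base and no self-condensation of 4.

4 ⇒ 2 + 3 (3 from 1). The chain bond between the CH2 on C5 and the nonenyl group is cut. C5 then comes from the chiral pool with its lactone ring already in place, so no resolution and no separate lactone construction are needed; this saves about three steps over building the lactone from a resolved terminal epoxide and a malonate. The demand is that copper-mediated substitution of the tosylate beats addition of 3 to the lactone carbonyl.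

## Other disconnections considered

Alternative 1: The cut is at the spiro carbon, through the C3–C3' bond and the ring B acyl–oxygen bond. In the forward sense the open-chain γ-keto acid A1 (C0 acid, C3 ketone, C1/C2 diol and C2 methyl ester in place, C5 oxygen as a silyl ether) would undergo an intramolecular Passerini reaction with tert-butyl isocyanide: α-addition of the isocyanide carbon to C3, capture of the nitrilium ion by the C0 carboxylate and a Mumm-type acyl shift to the C3 oxygen, giving the lactone amide A2.
- In its favour: one step creates the quaternary spiro carbon and ring B from an acyclic chain. The C1/C2 anti-diol of A1 could come from a tartrate-type building block and so is not subject to any facial choice; on this point the alternative is better than the chosen plan.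
- Against it here: the C3 configuration rests on acyclic 1,2-induction from C2 at a hindered ketone, and ketones are slow Passerini partners. A1 is a β-hydroxy ketone and α-ketol, open to retro-aldol and ketol shift. After the key step the hindered N-tert-butyl amide of A2 must be turned into the ring A lactone, and a methyl ester must be cleaved next to two lactones.
- Comparison: structurally, the chosen plan builds the carbon skeleton early and adds oxygen last, whereas this route forms carbon–carbon bonds at the most congested atom late. Mechanistically, each route has one uncertain facial event (equal). In step economy, A1 needs its own multi-step assembly plus two extra end-game operations, so the route is clearly longer.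

Alternative 2: The cut is the C5–O bond of ring A. In the forward sense the acid A3 (ring B complete, C1 as acetate, C2 hydroxy acid as an acetonide, C3 bearing the carboxyl and a 12-bromododecyl chain) would be oxidised by a Mn(OTf)2(pdp)-type catalyst (divalent manganese) with hydrogen peroxide. The carboxylate-bound metal–oxo species would abstract the γ-hydrogen at C5 and rebound to close ring A, giving A4.
- In its favour: no stereodefined C5 building block is needed, and C3 can be set without reference to C5, so the weak 1,3-induction of the chosen plan is avoided; on this point the alternative is better. The catalyst, not the substrate, selects the C5–H.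
- Against it here: C5 is one of eleven similar methylenes and is singled out only by the geometry of the directed hydrogen abstraction. The acid is α,α-disubstituted and electron-poor. The catalyst must be matched with three existing stereocentres. The electrophilic oxidant forces the alkene to be carried as a bromide and regenerated later, and acetate and acetonide must be removed at the end. A3 itself requires the whole C1–C3 triad to be built first.
- Comparison: structurally, this route cuts at the easiest stereocentre and leaves the hard triad unsolved, whereas the chosen key step solves the triad. Mechanistically, radical abstraction/rebound replaces polar conjugate addition; the chosen plan is better on chemoselectivity because the alkene stays unmasked, and the two are equal in resting on one selectivity event without close precedent. In step economy the alternative is worse by the masking, unmasking and deprotection steps.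

Alternative 3: The cut is the C1–C2 bond. In the forward sense the silyloxyacetate A5, the ester of the tertiary hydroxyl of 7, would be converted by LiN(i-Pr)2 into its ester enolate, which would add to the neighbouring α-keto ester carbonyl. This closes ring B and creates both carbinol centres, giving A6.
- In its favour: it branches from 7 of the chosen route. The C1 oxygen arrives at the right oxidation level, so no epoxide and no hot acid are needed; the end game is milder, and on this point the alternative is better. The step count from 7 is equal (acylation, aldol, deprotection against butenolide formation, epoxidation, acid step).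
- Against it here: there are two stereochemical questions (the face of C2, and C1 relative to C2) instead of one, and the anti relation of the two oxygens is not enforced by the mechanism. The closure is a 5-(enolendo)-exo-trig process, an unfavourable class by Baldwin's rules, although ester-enolate aldol lactonisations of α-acyloxy ketones are known. A strong amide base next to a very electrophilic keto ester invites acyl migration or cleavage.
- Comparison: structurally, both routes use the same tertiary ketol. Mechanistically, lithium chelation of the ketone with the C3' carbonyl is the same kind of argument as in the chosen plan for the C2 face (equal), but C1 depends on enolate geometry (worse). Because it shares 7, a close variant is kept as the reserve for the key step.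

Key step: step 5

Assumption: tosylate 2 is used as the purchased, enantiopure chiral-pool compound (from L-glutamic acid). A re-derivation of all configurations shows that 10, 11 and 13 correlate without epimerisation: C5 R, C3 S, epoxide oxygen syn to C3', invertive opening at C1 giving 3R,4R.

## Route

Step 1
Reactants: 1 9-bromonon-1-ene; 2 (S)-(5-oxooxolan-2-yl)methyl 4-methylbenzenesulfonate
Product: 4 (R)-5-(dec-9-en-1-yl)oxolan-2-one, via non-8-en-1-ylmagnesium bromide 3 (not isolated)
Conditions: 1, Mg, THF, 40 °C; then added slowly to 2, Li2CuCl4 (5 mol %), THF/NMP, −20 → 0 °C
Reagents that add atoms: none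
Why: Copper-catalysed alkyl–alkyl cross-coupling of a Grignard reagent with a primary tosylate (Kochi-type coupling): the organocopper species formed from 3 should substitute the tosylate at CH2 much faster than 3 adds to the lactone carbonyl while 3 is kept at low stationary concentration. No bond to C5 is made or broken, so the configuration of 2 is carried into 4; the descriptor changes from S to R only because the CH2 group loses its oxygen.

Step 2
Reactants: 4 (R)-5-(dec-9-en-1-yl)oxolan-2-one; 5 di-tert-butyl oxalate
Product: 6 tert-butyl 2-[(5R)-5-(dec-9-en-1-yl)-2-oxooxolan-3-yl]-2-oxoacetate (C3 epimers, largely enolised)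
Conditions: LiN(SiMe3)2 (2.2 equiv), THF, −78 °C; then 5 (1.2 equiv), −78 → −20 °C; AcOH quench
Reagents that add atoms: none
Why: Crossed Claisen condensation: the lithium enolate of 4 adds to one carbonyl of the non-enolisable oxalate and expels tert-butoxide, and the second equivalent of base converts 6 into its doubly stabilised enolate, which drives the equilibrium and prevents a second acylation. C3 of 6 is enolised, so no stereocentre needs control here.

Step 3
Reactants: 6 tert-butyl 2-[(5R)-5-(dec-9-en-1-yl)-2-oxooxolan-3-yl]-2-oxoacetate
Product: 7 tert-butyl 2-[(3S,5R)-5-(dec-9-en-1-yl)-3-hydroxy-2-oxooxolan-3-yl]-2-oxoacetate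
Conditions: NaN(SiMe3)2 (1.05 equiv), THF, −78 °C; then trans-3-phenyl-2-(phenylsulfonyl)oxaziridine (1.3 equiv), −78 → −40 °C; AcOH quench at −40 °C
Reagents that add atoms: trans-3-phenyl-2-(phenylsulfonyl)oxaziridine, O=S(=O)(c1ccccc1)N1OC1c1ccccc1
Why: Davis oxidation (electrophilic hydroxylation of a stabilised enolate by an N-sulfonyloxaziridine): the sodium enolate of 6 is planar at C3 and should take up oxygen on the lactone face opposite the C5 chain (1,3-induction across the envelope), which is the 3S configuration with the new oxygen trans to the chain. The oxaziridine transfers oxygen only to the carbanion and leaves the isolated alkene alone; the cold quench avoids acyl migration in the alkoxide of 7.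

Step 4
Reactants: 7 tert-butyl 2-[(3S,5R)-5-(dec-9-en-1-yl)-3-hydroxy-2-oxooxolan-3-yl]-2-oxoacetate; 8 (triphenylphosphoranylidene)ketene
Product: 10 tert-butyl (5S,8R)-8-(dec-9-en-1-yl)-2,6-dioxo-1,7-dioxaspiro[4.4]non-3-ene-4-carboxylate, via phosphoranylideneacetate ester 9 (not isolated)
Conditions: 7 dried azeotropically (toluene); 8 (1.3 equiv), toluene, 90 °C
Reagents that add atoms: none
Why: Bestmann butenolide synthesis: the acidic tertiary hydroxyl of 7 adds across the P=C=C unit of 8 to give ester ylide 9, whose carbon then undergoes an intramolecular Wittig reaction with the adjacent α-keto ester carbonyl, by far the most electrophilic carbonyl present, forming C1=C2 and closing ring B with loss of Ph3PO. C3 and C5 are not involved, so 10 carries the 5S,8R configuration set earlier.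

Step 5
Reactants: 10 tert-butyl (5S,8R)-8-(dec-9-en-1-yl)-2,6-dioxo-1,7-dioxaspiro[4.4]non-3-ene-4-carboxylate
Product: 11 tert-butyl (3S,4R,5S,8R)-8-(dec-9-en-1-yl)-3,4-epoxy-2,6-dioxo-1,7-dioxaspiro[4.4]nonane-4-carboxylate (cis-fused C1,C2-epoxide, oxygen syn to the ring A carbonyl)
Conditions: t-BuOOH (anhydrous, in decane, 1.5 equiv), n-BuLi (1.3 equiv), THF/toluene, −78 °C; then 10, −78 → −20 °C; aq. Na2SO3, NH4Cl
Reagents that add atoms: tert-butyl hydroperoxide, CC(C)(C)OO
Why: This is a Weitz–Scheffer nucleophilic epoxidation in its anhydrous lithium tert-butyl peroxide form, a known reaction of α,β-unsaturated esters, lactones and doubly activated alkenes. The peroxide oxygen adds to C1, the unsubstituted β-carbon of the C2 ester, because C2 is shielded by the quaternary C3, and the resulting C2 ester enolate then attacks the proximal peroxide oxygen and expels tert-butoxide, a 3-exo-tet closure that forms the C2–O bond and the oxirane. Both C–O bonds are made on the same face of the flat five-membered ring, so the epoxide is necessarily cis-fused and C1 and C2 are set together by a single facial choice. That choice should favour the face syn to C3', because this arm is a planar sp2 carbon with nothing pointing over ring B, whereas C4 projects a C–H over C2 and carries C5, whose chain is cis to C2 on ring A and so lies on the same side. The lithium counter-ion can in addition bridge the peroxide oxygen and the C3' carbonyl oxygen and deliver the reagent to that face, which is why a weakly coordinating THF/toluene medium at low temperature is chosen. Chemoselectivity rests on the nucleophilic character of the oxidant: the isolated alkene is inert, the hindered peroxide and tert-butoxide should add to the lactone carbonyls only reversibly at −78 to −20 °C, and the tert-butyl ester resists acyl attack. The intermediate enolate should not expel the ring oxygen from C3, because the C3–O bond lies in the nodal plane of the enolate, and 10 has no acidic hydrogen through which it could epimerise (C3 is quaternary). The step therefore needs only face selectivity, which is the one point of the route with an uncertain margin.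

Step 6
Reactants: 11 tert-butyl (3S,4R,5S,8R)-8-(dec-9-en-1-yl)-3,4-epoxy-2,6-dioxo-1,7-dioxaspiro[4.4]nonane-4-carboxylate
Product: 13 (3R,4R,5S,8R)-8-(dec-9-en-1-yl)-3,4-dihydroxy-2,6-dioxo-1,7-dioxaspiro[4.4]nonane-4-carboxylic acid (CNP0281847.1), via epoxy acid 12 (not isolated)
Conditions: TFA/CH2Cl2 (1:3), 0 °C → rt; evaporate; then 0.2 M aq. HClO4/1,4-dioxane (1:1), 70 °C; extract, concentrate from toluene
Reagents that add atoms: water, O
Why: The tert-butyl ester is cleaved by acidolysis through the tert-butyl cation, and the glycidic acid 12 is then hydrated under acid catalysis by SN2 attack of water at C1, the only epoxide carbon that is not quaternary, as in the conversion of cis-epoxysuccinic acid into tartaric acid. Attack anti to the epoxide oxygen inverts C1 (3S → 3R) while C2 keeps its oxygen and configuration (4R), giving the trans diol. Any lactone opening under these conditions is reversible, proceeds by acyl–oxygen cleavage and so does not touch C5.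

## Compound list

1 | 9-bromonon-1-ene | C=CCCCCCCCBr | starting material
2 | (S)-(5-oxooxolan-2-yl)methyl 4-methylbenzenesulfonate | Cc1ccc(cc1)S(=O)(=O)OC[C@@H]1CCC(=O)O1 | starting material
3 | non-8-en-1-ylmagnesium bromide | C=CCCCCCCC[Mg]Br | intermediate (not isolated)
4 | (R)-5-(dec-9-en-1-yl)oxolan-2-one | C=CCCCCCCCC[C@@H]1CCC(=O)O1 | intermediate
5 | di-tert-butyl oxalate | CC(C)(C)OC(=O)C(=O)OC(C)(C)C | starting material
6 | tert-butyl 2-[(5R)-5-(dec-9-en-1-yl)-2-oxooxolan-3-yl]-2-oxoacetate (C3 epimers, enolised) | C=CCCCCCCCC[C@@H]1CC(C(=O)C(=O)OC(C)(C)C)C(=O)O1 | intermediate
7 | tert-butyl 2-[(3S,5R)-5-(dec-9-en-1-yl)-3-hydroxy-2-oxooxolan-3-yl]-2-oxoacetate | C=CCCCCCCCC[C@@H]1C[C@](O)(C(=O)C(=O)OC(C)(C)C)C(=O)O1 | intermediate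
8 | (triphenylphosphoranylidene)ketene | O=C=C=P(c1ccccc1)(c1ccccc1)c1ccccc1 | starting material
9 | (3S,5R)-3-(2-tert-butoxy-2-oxoacetyl)-5-(dec-9-en-1-yl)-2-oxooxolan-3-yl 2-(triphenyl-λ5-phosphanylidene)acetate | C=CCCCCCCCC[C@@H]1C[C@](OC(=O)C=P(c2ccccc2)(c2ccccc2)c2ccccc2)(C(=O)C(=O)OC(C)(C)C)C(=O)O1 | intermediate (not isolated)
10 | tert-butyl (5S,8R)-8-(dec-9-en-1-yl)-2,6-dioxo-1,7-dioxaspiro[4.4]non-3-ene-4-carboxylate | C=CCCCCCCCC[C@@H]1C[C@@]2(OC(=O)C=C2C(=O)OC(C)(C)C)C(=O)O1 | intermediate
11 | tert-butyl (3S,4R,5S,8R)-8-(dec-9-en-1-yl)-3,4-epoxy-2,6-dioxo-1,7-dioxaspiro[4.4]nonane-4-carboxylate | C=CCCCCCCCC[C@@H]1C[C@@]2(OC(=O)[C@H]3O[C@@]23C(=O)OC(C)(C)C)C(=O)O1 | intermediate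
12 | (3S,4R,5S,8R)-8-(dec-9-en-1-yl)-3,4-epoxy-2,6-dioxo-1,7-dioxaspiro[4.4]nonane-4-carboxylic acid | C=CCCCCCCCC[C@@H]1C[C@@]2(OC(=O)[C@H]3O[C@@]23C(=O)O)C(=O)O1 | intermediate (not isolated)
13 | (3R,4R,5S,8R)-8-(dec-9-en-1-yl)-3,4-dihydroxy-2,6-dioxo-1,7-dioxaspiro[4.4]nonane-4-carboxylic acid | C=CCCCCCCCC[C@@H]1C[C@@]2(OC(=O)[C@H](O)[C@]2(O)C(=O)O)C(=O)O1 | target

## Step count and least certain steps

Total step count: 6 (3 is made and used in the flask within step 1). Longest linear sequence: 6 steps, from 2 to 13.

Step 5 (key step). The most likely failure is poor facial selectivity, with peroxide addition also on the face syn to C4, because the two arms on C3 differ only modestly in size and the lithium contact to the C3' carbonyl may be lost in a coordinating medium. A second risk is acyl attack on a lactone if the mixture is warmed too far. Fallback, from 7 and back at 13: the tertiary hydroxyl of 7 is acylated with (4-methoxybenzyloxy)acetyl chloride (pyridine, DMAP, CH2Cl2) to give the (4-methoxybenzyloxy)acetate F1. LiN(SiMe3)2 in THF at −78 °C then forms the ester enolate, which adds to the neighbouring keto ester carbonyl (intramolecular aldol), forming the C1–C2 bond and ring B to give the C1-O-(4-methoxybenzyl) C2-hydroxy spiro bis-lactone tert-butyl ester F2. TFA/anisole in CH2Cl2 removes the benzylic ether and the tert-butyl ester together and returns 13. Here the C2 face would depend on lithium chelation between the ketone and the C3' carbonyl, and C1 on the enolate geometry.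

Step 3. The most likely failure is weak 1,3-induction, with oxygen transfer to both faces of the nearly flat enolate, because the chain is three atoms away and pseudo-equatorial. Base-induced acyl shift or loss of the oxalyl group from the product alkoxide on warming is a second risk. Fallback, from 6 and back at 7: substrate control is replaced by reagent control, using an enantiopure (camphorsulfonyl)oxaziridine in its matched pairing with the sodium enolate of 6 (both antipodes are available), so that the reagent and not the remote chain selects the face. No new compound is involved (F0); any remaining epimer would be removed at the rigid spiro stage 10.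

Step 6. The most likely failure is loss of CO2 from the glycidic acid 12 on heating (decarboxylative epoxide opening), competing with the slow hydration of a doubly deactivated epoxide. Translactonisation in hot acid is a second risk. Fallback, from 11 and back at 13: the epoxide is hydrated while the carboxyl is still masked, with Sc(OTf)3 (10 mol %) in MeCN/H2O at 40 °C (Lewis-acid-catalysed anti hydration at C1), giving the diol tert-butyl ester F3. TFA/CH2Cl2 at room temperature then gives 13, so the free epoxy acid is never heated.

Step 4. The most likely failure is sluggish addition of the hindered, hydrogen-bonded tertiary hydroxyl (or of the hydrated keto ester) to 8, so that prolonged heating leads to ketol rearrangement. Fallback, from 7 and back at 10: 7 is esterified with 2-(diethoxyphosphoryl)acetic acid (N,N'-diisopropylcarbodiimide, DMAP, CH2Cl2) to the phosphonoacetate F4. LiCl and i-Pr2NEt in MeCN then bring about an intramolecular Horner–Wadsworth–Emmons olefination of the keto ester carbonyl, closing ring B to 10.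

Step 1. The most likely failure is addition of the Grignard reagent to the lactone carbonyl in competition with the copper-mediated substitution, because tosylates couple more slowly than halides. Fallback, from 3 and back at 4: 3 is added to (R)-epichlorohydrin with CuI (10 mol %) in THF at −40 °C, opening the epoxide at CH2 to give (R)-1-chlorododec-11-en-2-ol F5. NaOEt and diethyl malonate in EtOH at reflux convert F5, through (R)-2-(dec-9-en-1-yl)oxirane F6 formed in the flask, into ethyl (5R)-5-(dec-9-en-1-yl)-2-oxooxolane-3-carboxylate F7. LiCl in wet DMSO at 150 °C (Krapcho dealkoxycarbonylation) then gives 4.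

## Further compounds

F1 | step 5 | (3S,5R)-3-(2-tert-butoxy-2-oxoacetyl)-5-(dec-9-en-1-yl)-2-oxooxolan-3-yl 2-[(4-methoxybenzyl)oxy]acetate | C=CCCCCCCCC[C@@H]1C[C@](OC(=O)COCc2ccc(OC)cc2)(C(=O)C(=O)OC(C)(C)C)C(=O)O1
F2 | step 5 | tert-butyl (3R,4R,5S,8R)-8-(dec-9-en-1-yl)-4-hydroxy-3-[(4-methoxybenzyl)oxy]-2,6-dioxo-1,7-dioxaspiro[4.4]nonane-4-carboxylate | C=CCCCCCCCC[C@@H]1C[C@@]2(OC(=O)[C@H](OCc3ccc(OC)cc3)[C@]2(O)C(=O)OC(C)(C)C)C(=O)O1
F0 | step 3 | none | none
F3 | step 6 | tert-butyl (3R,4R,5S,8R)-8-(dec-9-en-1-yl)-3,4-dihydroxy-2,6-dioxo-1,7-dioxaspiro[4.4]nonane-4-carboxylate | C=CCCCCCCCC[C@@H]1C[C@@]2(OC(=O)[C@H](O)[C@]2(O)C(=O)OC(C)(C)C)C(=O)O1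
F4 | step 4 | (3S,5R)-3-(2-tert-butoxy-2-oxoacetyl)-5-(dec-9-en-1-yl)-2-oxooxolan-3-yl 2-(diethoxyphosphoryl)acetate | C=CCCCCCCCC[C@@H]1C[C@](OC(=O)CP(=O)(OCC)OCC)(C(=O)C(=O)OC(C)(C)C)C(=O)O1
F5 | step 1 | (R)-1-chlorododec-11-en-2-ol | ClC[C@H](O)CCCCCCCCC=C
F6 | step 1 | (R)-2-(dec-9-en-1-yl)oxirane | C=CCCCCCCCC[C@@H]1CO1
F7 | step 1 | ethyl (5R)-5-(dec-9-en-1-yl)-2-oxooxolane-3-carboxylate (C3 epimers) | C=CCCCCCCCC[C@@H]1CC(C(=O)OCC)C(=O)O1
A1 | alternative 1 | (2R,3R,6R)-6-[(tert-butyldimethylsilyl)oxy]-2,3-dihydroxy-3-(methoxycarbonyl)-4-oxohexadec-15-enoic acid | C=CCCCCCCCC[C@@H](O[Si](C)(C)C(C)(C)C)CC(=O)[C@@](O)(C(=O)OC)[C@@H](O)C(=O)O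
A2 | alternative 1 | methyl (2S,3R,4R)-2-(tert-butylcarbamoyl)-2-[(2R)-2-[(tert-butyldimethylsilyl)oxy]dodec-11-en-1-yl]-3,4-dihydroxy-5-oxooxolane-3-carboxylate | C=CCCCCCCCC[C@@H](O[Si](C)(C)C(C)(C)C)C[C@@]1(OC(=O)[C@H](O)[C@]1(O)C(=O)OC)C(=O)NC(C)(C)C
A3 | alternative 2 | 9-(acetyloxy)-6-(12-bromododecyl)-2,2-dimethyl-4,8-dioxo-1,3,7-trioxaspiro[4.4]nonane-6-carboxylic acid, configured at C1, C2 and C3 as in 13 | BrCCCCCCCCCCCC[C@]1(C(=O)O)OC(=O)[C@H](OC(C)=O)[C@@]12OC(C)(C)OC2=O
A4 | alternative 2 | spiro bis-lactone of the type of 13 with a 10-bromodecyl chain on C5, the C1 hydroxyl as acetate and the C2 hydroxy acid as its isopropylidene 1,3-dioxolan-4-one, configured at C1, C2, C3 and C5 as in 13 | O=C1O[C@H](CCCCCCCCCCBr)C[C@@]12OC(=O)[C@H](OC(C)=O)[C@@]23OC(C)(C)OC3=O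
A5 | alternative 3 | (3S,5R)-3-(2-tert-butoxy-2-oxoacetyl)-5-(dec-9-en-1-yl)-2-oxooxolan-3-yl 2-[(tert-butyldimethylsilyl)oxy]acetate | C=CCCCCCCCC[C@@H]1C[C@](OC(=O)CO[Si](C)(C)C(C)(C)C)(C(=O)C(=O)OC(C)(C)C)C(=O)O1
A6 | alternative 3 | tert-butyl (3R,4R,5S,8R)-3-[(tert-butyldimethylsilyl)oxy]-8-(dec-9-en-1-yl)-4-hydroxy-2,6-dioxo-1,7-dioxaspiro[4.4]nonane-4-carboxylate | C=CCCCCCCCC[C@@H]1C[C@@]2(OC(=O)[C@H](O[Si](C)(C)C(C)(C)C)[C@]2(O)C(=O)OC(C)(C)C)C(=O)O1
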